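**Retrosynthetic overview**

- The target is a diaryl ether; the last step only removes three O-alkyl groups (ethyl on ring B O2, tert-butyl on the ring B carboxyl, benzyl on ring A O5).
- The strategy rests on ring B, numbered C1 (carboxyl), C2 (hydroxyl), C3 (chlorine), C4 (methyl), C5 (hydrogen), C6 (aryloxy). C1, C6, C5 and C4 with their substituents are C3, C4, C5 and C6 of a 4-aryloxy-6-methyl-2-pyrone-3-carboxylate. The C2(O)–C3(Cl) pair is a chloroketene acetal. Ring B is therefore cut at C1–C2 and C3–C4, and the cycloadduct loses carbon dioxide and an alcohol.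
- The ring A–O–C6 bond is made before that, by addition-elimination of the ring A phenol at C4 of the pyrone 4-tosylate. The pyrone comes from di-tert-butyl malonate and acetylketene (from 2,2,6-trimethyl-4H-1,3-dioxin-4-one).
- The ring A phenol comes from 2-hydroxy-3-methoxybenzoic acid by Elbs oxidation at C5, esterification and 5-O-benzylation. The acetal is used as its diethyl member, made in one step from commercial 1,1-dichloro-2,2-diethoxyethane; the ethoxy group it leaves on ring B is only a protecting group.
- Ring order: ring A is bought, the pyrone ring is closed second, ring B is formed last.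

Key step: step 8

Remark: the ethyl ether that the diethyl acetal leaves beside the ring B carboxyl is assumed to respond to chelation-controlled BCl3 cleavage as the corresponding methyl ether does, only more slowly.

**Route**

Step 1
Reactants: 1 2-hydroxy-3-methoxybenzoic acid
Product: 3 2,5-dihydroxy-3-methoxybenzoic acid, via aryl sulfate 2 (not isolated)
Conditions: K2S2O8, aq KOH, 0–20 °C; then HCl, 90 °C
Reagents that add atoms: potassium peroxodisulfate, [K+].[K+].[O-]S(=O)(=O)OOS(=O)(=O)[O-]
Why: Elbs persulfate oxidation, in which the phenoxide attacks the peroxide oxygen through C5, the only position para to the phenol oxygen, and the resulting aryl sulfate is hydrolysed by acid to the hydroquinone.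

Step 2
Reactants: 3 2,5-dihydroxy-3-methoxybenzoic acid
Product: 4 methyl 2,5-dihydroxy-3-methoxybenzoate
Conditions: MeOH, H2SO4 (cat.), reflux, N2
Reagents that add atoms: methanol, CO
Why: Fischer esterification, run under acid and nitrogen because the hydroquinone is stable there but would oxidise in air under base.

Step 3
Reactants: 4 methyl 2,5-dihydroxy-3-methoxybenzoate
Product: 5 methyl 5-(benzyloxy)-2-hydroxy-3-methoxybenzoate
Conditions: BnBr (1.0 equiv), K2CO3 (1.0 equiv), acetone, 20–40 °C
Reagents that add atoms: benzyl bromide, BrCc1ccccc1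
Why: Williamson ether synthesis that should take the 5-hydroxyl only, since the 2-hydroxyl is hydrogen-bonded to the ester carbonyl and flanked by the ester and the methoxy group, the selectivity known for gentisate esters.

Step 4
Reactants: 6 di-tert-butyl malonate; 7 2,2,6-trimethyl-4H-1,3-dioxin-4-one
Product: 11 tert-butyl 4-hydroxy-6-methyl-2-oxo-2H-pyran-3-carboxylate, via acetylketene 8 (not isolated), via acylmalonate 9 (not isolated), via acylketene 10 (not isolated)
Conditions: NaH (1.0 equiv), THF, 0 °C; 7, toluene, 110 °C; AcOH, then toluene, 90–110 °C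
Reagents that add atoms: none
Why: C-acylation of the malonate enolate by acetylketene, released from the dioxinone by retro-(4+2) loss of acetone, gives 9, whose β-keto tert-butyl ester loses tert-butanol on heating to acylketene 10, which the enol oxygen of the 5-oxo group captures to close the pyrone, the same lactonisation that converts β,δ-diketo dioxinones into 4-hydroxy-2-pyrones; neutral conditions avoid the competing carbon-Claisen closure to a phloroglucinol.

Step 5
Reactants: 11 tert-butyl 4-hydroxy-6-methyl-2-oxo-2H-pyran-3-carboxylate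
Product: 12 tert-butyl 6-methyl-4-[(4-methylbenzenesulfonyl)oxy]-2-oxo-2H-pyran-3-carboxylate
Conditions: TsCl, Et3N, DMAP (cat.), CH2Cl2, 0 °C
Reagents that add atoms: 4-methylbenzenesulfonyl chloride, Cc1ccc(S(=O)(=O)Cl)cc1
Why: O-sulfonylation of a vinylogous carboxylic acid, whose 4-oxygen is the only nucleophilic site once deprotonated by the amine.

Step 6
Reactants: 12 tert-butyl 6-methyl-4-[(4-methylbenzenesulfonyl)oxy]-2-oxo-2H-pyran-3-carboxylate; 5 methyl 5-(benzyloxy)-2-hydroxy-3-methoxybenzoate
Product: 13 tert-butyl 4-[4-(benzyloxy)-2-methoxy-6-(methoxycarbonyl)phenoxy]-6-methyl-2-oxo-2H-pyran-3-carboxylate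
Conditions: Cs2CO3 (1.0 equiv), MeCN, 20–50 °C
Reagents that add atoms: none
Why: Addition-elimination (vinylogous acyl substitution) at pyrone C4, which is β to both the lactone and the ester carbonyl, so even the hindered phenoxide of 5 should add there and expel tosylate, a far easier way to this crowded diaryl-type ether than any arylation.

Step 7
Reactants: 14 1,1-dichloro-2,2-diethoxyethane
Product: 15 2-chloro-1,1-diethoxyethene (chloroketene diethyl acetal)
Conditions: KOtBu (1.1 equiv), THF, 0 → 60 °C; distil, store over K2CO3
Reagents that add atoms: none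
Why: E2 dehydrochlorination of an α-halo acetal by a hindered alkoxide, the classical ketene acetal synthesis, in which the acetal hydrogen and one chlorine leave so that one chlorine stays on the alkene carbon.

Step 8
Reactants: 13 tert-butyl 4-[4-(benzyloxy)-2-methoxy-6-(methoxycarbonyl)phenoxy]-6-methyl-2-oxo-2H-pyran-3-carboxylate; 15 2-chloro-1,1-diethoxyethene
Product: 18 tert-butyl 6-[4-(benzyloxy)-2-methoxy-6-(methoxycarbonyl)phenoxy]-3-chloro-2-ethoxy-4-methylbenzoate, via bridged lactone 16 (not isolated), via cyclohexadiene 17 (not isolated)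
Conditions: 15 (5 equiv), iPr2NEt (0.1 equiv), toluene, 110–140 °C, sealed tube
Reagents that add atoms: none
Why: This is the inverse-electron-demand Diels-Alder reaction of a 2-pyrone-3-carboxylate with a ketene acetal, the known route from such pyrones to 2-alkoxybenzoates, extended here to a chlorinated acetal and a 4-aryloxy-6-methyl pyrone, which is why heat is needed. The ester and lactone carbonyls make pyrone C6 the electrophilic diene terminus, so the nucleophilic chlorine-bearing carbon of 15 bonds there and the acetal carbon bonds to pyrone C3; ring B is thus closed by intermolecular (4+2) addition, forming its C1–C2 and C3–C4 bonds in bridged lactone 16. Retro-(4+2) loss of carbon dioxide gives cyclohexadiene 17. Ionisation of one ethoxy group and loss of the only removable ring proton, the one on the chlorine-bearing carbon, then aromatises 17, so ethanol and not hydrogen chloride is expelled and the chlorine is kept. The stereocentres of 16 and 17 are transient and the product has none. The step needs the orientation that puts the acetal carbon next to the ester, which the polarisation of the pyrone by its 3-ester secures, and it needs bonding at C6 to outrun addition at C4, which the donor aryloxy group and the quaternary centre that would form there disfavour; the amine keeps the medium free of acid so the acetal and the tert-butyl ester survive.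

Step 9
Reactants: 18 tert-butyl 6-[4-(benzyloxy)-2-methoxy-6-(methoxycarbonyl)phenoxy]-3-chloro-2-ethoxy-4-methylbenzoate
Product: 19 3-chloro-2-hydroxy-6-[4-hydroxy-2-methoxy-6-(methoxycarbonyl)phenoxy]-4-methylbenzoic acid (isodihydromaldoxin)
Conditions: BCl3 (6 equiv), C6HMe5 (3 equiv), CH2Cl2, −78 → 20 °C; H2O
Reagents that add atoms: none
Why: Lewis acid dealkylation in which BCl3 should cleave the tert-butyl ester, the benzyl ether (benzyl cation trapped by pentamethylbenzene in a Friedel-Crafts reaction) and, through a six-membered boron chelate with the neighbouring carboxyl, the ring B ethyl ether, while the unchelated ring A methoxy and the methyl ester are not activated at this temperature.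

**Compound list**

1 | 2-hydroxy-3-methoxybenzoic acid | COc1cccc(C(=O)O)c1O | starting material
2 | potassium 3-carboxy-4-hydroxy-5-methoxyphenyl sulfate (aryl sulfate, not isolated) | COc1cc(OS(=O)(=O)[O-])cc(C(=O)O)c1O.[K+] | intermediate
3 | 2,5-dihydroxy-3-methoxybenzoic acid | COc1cc(O)cc(C(=O)O)c1O | intermediate
4 | methyl 2,5-dihydroxy-3-methoxybenzoate | COC(=O)c1cc(O)cc(OC)c1O | intermediate
5 | methyl 5-(benzyloxy)-2-hydroxy-3-methoxybenzoate | COC(=O)c1cc(OCc2ccccc2)cc(OC)c1O | intermediate
6 | di-tert-butyl malonate | CC(C)(C)OC(=O)CC(=O)OC(C)(C)C | starting material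
7 | 2,2,6-trimethyl-4H-1,3-dioxin-4-one | CC1=CC(=O)OC(C)(C)O1 | starting material
8 | acetylketene (3-oxobut-1-en-1-one, not isolated) | CC(=O)C=C=O | intermediate
9 | di-tert-butyl 2-(3-oxobutanoyl)propanedioate (acylmalonate, formed as its sodium enolate, not isolated) | CC(=O)CC(=O)C(C(=O)OC(C)(C)C)C(=O)OC(C)(C)C | intermediate
10 | tert-butyl 2-(oxomethylidene)-3,5-dioxohexanoate (acylketene, not isolated) | CC(=O)CC(=O)C(=C=O)C(=O)OC(C)(C)C | intermediate
11 | tert-butyl 4-hydroxy-6-methyl-2-oxo-2H-pyran-3-carboxylate | Cc1cc(O)c(C(=O)OC(C)(C)C)c(=O)o1 | intermediate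
12 | tert-butyl 6-methyl-4-[(4-methylbenzenesulfonyl)oxy]-2-oxo-2H-pyran-3-carboxylate | Cc1cc(OS(=O)(=O)c2ccc(C)cc2)c(C(=O)OC(C)(C)C)c(=O)o1 | intermediate
13 | tert-butyl 4-[4-(benzyloxy)-2-methoxy-6-(methoxycarbonyl)phenoxy]-6-methyl-2-oxo-2H-pyran-3-carboxylate | Cc1cc(Oc2c(OC)cc(OCc3ccccc3)cc2C(=O)OC)c(C(=O)OC(C)(C)C)c(=O)o1 | intermediate
14 | 1,1-dichloro-2,2-diethoxyethane (dichloroacetaldehyde diethyl acetal) | CCOC(OCC)C(Cl)Cl | starting material
15 | 2-chloro-1,1-diethoxyethene (chloroketene diethyl acetal) | CCOC(OCC)=CCl | intermediate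
16 | tert-butyl 5-[4-(benzyloxy)-2-methoxy-6-(methoxycarbonyl)phenoxy]-7-chloro-8,8-diethoxy-1-methyl-3-oxo-2-oxabicyclo[2.2.2]oct-5-ene-4-carboxylate (bridged lactone, racemic, either configuration at the chlorine-bearing carbon, not isolated) | O=C1OC2(C)C=C(Oc3c(OC)cc(OCc4ccccc4)cc3C(=O)OC)C1(C(=O)OC(C)(C)C)C(OCC)(OCC)C2Cl | intermediate
17 | tert-butyl 2-[4-(benzyloxy)-2-methoxy-6-(methoxycarbonyl)phenoxy]-5-chloro-6,6-diethoxy-4-methylcyclohexa-1,3-diene-1-carboxylate (racemic, not isolated) | CCOC1(OCC)C(Cl)C(C)=CC(Oc2c(OC)cc(OCc3ccccc3)cc2C(=O)OC)=C1C(=O)OC(C)(C)C | intermediate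
18 | tert-butyl 6-[4-(benzyloxy)-2-methoxy-6-(methoxycarbonyl)phenoxy]-3-chloro-2-ethoxy-4-methylbenzoate | CCOc1c(Cl)c(C)cc(Oc2c(OC)cc(OCc3ccccc3)cc2C(=O)OC)c1C(=O)OC(C)(C)C | intermediate
19 | 3-chloro-2-hydroxy-6-[4-hydroxy-2-methoxy-6-(methoxycarbonyl)phenoxy]-4-methylbenzoic acid (isodihydromaldoxin) | COC(=O)c1cc(O)cc(OC)c1Oc1cc(C)c(Cl)c(O)c1C(=O)O | target

**Step count and risks**

Total steps: 9. Longest linear sequence: 6 steps (1, 2, 3, 6, 8, 9).

Steps most likely to fail:

1. Step 8. The cycloaddition may be too slow, because the 4-aryloxy group donates into the diene and crowds C3 while the chlorine lowers the nucleophilicity of the acetal. Thermal loss of the tert-butyl group, oligomerisation of the acetal or displacement of the ring A phenoxide at C4 could then win.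
 Fallback, setting out from 13 and coming back at 19: 13 is heated in toluene at 110 °C with commercial 1,1-diethoxyethene, the unhindered parent dienophile of this reaction class, to give tert-butyl 6-[4-(benzyloxy)-2-methoxy-6-(methoxycarbonyl)phenoxy]-2-ethoxy-4-methylbenzoate F1. A limited amount of BCl3 at −78 °C without a cation scavenger should cleave the tert-butyl ester and the chelated ethyl ether but leave the unchelated benzyl ether, giving 6-[4-(benzyloxy)-2-methoxy-6-(methoxycarbonyl)phenoxy]-2-hydroxy-4-methylbenzoic acid F2. The single free phenol is then chlorinated under ortho-selective conditions (1,3-dichloro-5,5-dimethylhydantoin, catalytic diisopropylammonium chloride, toluene) at C3, which is ortho to the hydroxyl and less hindered than C5 beside the aryloxy group, to give 6-[4-(benzyloxy)-2-methoxy-6-(methoxycarbonyl)phenoxy]-3-chloro-2-hydroxy-4-methylbenzoic acid F3. Debenzylation with BCl3 and pentamethylbenzene gives 19. The weak point is the C3/C5 selectivity of the chlorination, which the main route avoids.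

2. Step 6. The hindered, hydrogen-bonded phenoxide may attack the sulfonyl sulfur instead of C4 (sulfonyl transfer), or open the lactone at C2 or C6.
 Fallback, setting out from 11 and coming back at 13: 11 is treated with 1-chloro-N,N,2-trimethylprop-1-en-1-amine in CH2Cl2 at 0 °C, neutral conditions that spare the tert-butyl ester, to give tert-butyl 4-chloro-6-methyl-2-oxo-2H-pyran-3-carboxylate F4. This vinylogous acid chloride has no sulfonyl group to be attacked, and with phenol 5 and Cs2CO3 in MeCN it should give 13.

3. Step 9. Cleavage of the ethyl ether may be incomplete at temperatures that still spare the ring A methoxy, and benzyl cations may alkylate the electron-rich rings while the slower ether cleavage is forced.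
 Fallback, setting out from 18 and coming back at 19: the benzyl ether is removed first by hydrogenolysis (H2, Pd/C, EtOAc, 20 °C, stopped after one equivalent of hydrogen to keep the aryl chloride), giving tert-butyl 3-chloro-2-ethoxy-6-[4-hydroxy-2-methoxy-6-(methoxycarbonyl)phenoxy]-4-methylbenzoate F5. BCl3 alone in CH2Cl2 then only has to cleave the tert-butyl ester and the chelated ethyl ether, giving 19.

**Further compounds**

F1 | step 8 | tert-butyl 6-[4-(benzyloxy)-2-methoxy-6-(methoxycarbonyl)phenoxy]-2-ethoxy-4-methylbenzoate | CCOc1cc(C)cc(Oc2c(OC)cc(OCc3ccccc3)cc2C(=O)OC)c1C(=O)OC(C)(C)C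
F2 | step 8 | 6-[4-(benzyloxy)-2-methoxy-6-(methoxycarbonyl)phenoxy]-2-hydroxy-4-methylbenzoic acid | COC(=O)c1cc(OCc2ccccc2)cc(OC)c1Oc1cc(C)cc(O)c1C(=O)O
F3 | step 8 | 6-[4-(benzyloxy)-2-methoxy-6-(methoxycarbonyl)phenoxy]-3-chloro-2-hydroxy-4-methylbenzoic acid | COC(=O)c1cc(OCc2ccccc2)cc(OC)c1Oc1cc(C)c(Cl)c(O)c1C(=O)O
F4 | step 6 | tert-butyl 4-chloro-6-methyl-2-oxo-2H-pyran-3-carboxylate | Cc1cc(Cl)c(C(=O)OC(C)(C)C)c(=O)o1
F5 | step 9 | tert-butyl 3-chloro-2-ethoxy-6-[4-hydroxy-2-methoxy-6-(methoxycarbonyl)phenoxy]-4-methylbenzoate | CCOc1c(Cl)c(C)cc(Oc2c(OC)cc(O)cc2C(=O)OC)c1C(=O)OC(C)(C)C
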